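At the charges, a molecule of complex with one exchanged meets incoming ligand 162 times as fast as it meets capture agent, yet that lead holds only for as long as the exchange does not run back.

| flask | starting complex | incoming ligand | leaving ligand | capture agent | temperature | time | remark |
|---|---|---|---|---|---|---|---|
| summer | 0.010 M | 5.00 mM (fed, over 4.0 d) | 5.00 mM | 0.500 mM | 110 °C | 6.0 d | all else is in the flask from the start; the feed brings no volume worth counting |
| autumn | 0.010 M | 5.00 mM | 5.00 mM | 0.500 mM | 110 °C | 6.0 d | everything together at the start |
| noon | 0.010 M (fed, over 4.0 d) | 5.00 mM | 5.00 mM | 0.500 mM |  | 6.0 d | the addition at 80 °C, then warmed to 110 °C; the feed brings no volume worth counting |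
| winter | 0.010 M (fed, over 4.0 d) | 5.00 mM | 5.00 mM | 0.500 mM | 110 °C | 6.0 d | all else is in the flask from the start; the feed brings no volume worth counting |

    complex with one exchanged + capture agent → trapped intermediate (k1 = 2.6 × 10⁻⁴ M⁻¹ s⁻¹, Ea1 = 84.0 kJ mol⁻¹)
    starting complex + incoming ligand ⇌ leaving ligand + complex with one exchanged (K2 = 0.33, k2 = 0.0017 M⁻¹ s⁻¹, Ea2 = 62.0 kJ mol⁻¹, ΔH2 = −69.0 kJ mol⁻¹)
    complex with one exchanged + incoming ligand ⇌ leaving ligand + complex with two exchanged (K3 = 0.17, k3 = 0.0042 M⁻¹ s⁻¹, Ea3 = 72.0 kJ mol⁻¹, ΔH3 = −37.0 kJ mol⁻¹)
    (constants at 110 °C)

1. which flask leads in share of complex with two exchanged in complex with two exchanged plus trapped intermediate ("all alike" within 1.5 percentage points) (summer / autumn / noon / winter / all alike)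
2. share of complex with two exchanged in complex with two exchanged plus trapped intermediate at the end, summer
3. share of complex with two exchanged in complex with two exchanged plus trapped intermediate at the end, autumn
4. share of complex with two exchanged in complex with two exchanged plus trapped intermediate at the end, noon
5. share of complex with two exchanged in complex with two exchanged plus trapped intermediate at the end, winter

- constants are those at 110 °C; use the activation energies and enthalpies for any other temperature

We follow that molecule to its fork. In one extreme version of the flask nothing runs back, so each molecule forks once, and this selectivity factor gives a share of 99.4 %. In the other extreme the exchanges are in balance and the 0.500 mM of capture agent has become trapped intermediate. Solving the second step's equilibrium from the charges, before any trapping and with the third step neglected, moves 1.51 mM of ligand, which puts [incoming ligand] at 3.49 mM and [leaving ligand] at 6.51 mM; we shall need these two values below. Solved again with the 0.500 mM taken out of the complex with one exchanged, the same equilibrium moves 1.78 mM of ligand and leaves 1.28 mM of complex with one exchanged. The third step then holds 0.104 mM of complex with two exchanged, so this extreme gives a share of 17.2 %.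

The real flasks lie between these, because the exchange relaxes with a half-time near 3.76 h, shorter than the 6.0 d of the run, while a molecule of complex with one exchanged waits 89.0 d for capture agent, longer than the run. So we take the exchange as in balance and hold capture agent at its charge. Complex with two exchanged then stands at K3 [incoming ligand]/[leaving ligand] times [complex with one exchanged], and trapped intermediate grows at the trapping constant times [capture agent] times that same [complex with one exchanged], which cancels from the comparison. The result, 8.13 d, is our crossing time, the stay at 110 °C after which as much trapped intermediate stands as complex with two exchanged. The share is the crossing time over the crossing time plus the stay.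

Autumn stays 6.0 d, which gives 57.5 %. In summer and winter, [complex with one exchanged] climbs roughly straight from nothing during the feed, so the feed counts as half its length, and both flasks give 67.0 %. In noon, trapping at 80 °C runs at 0.106 of its pace at 110 °C, so the stay shrinks to 2.21 d and the share is 78.6 %, higher than in summer and winter.

The forecast gives 67 % for summer, 58 % for autumn, 77 % for noon and 65 % for winter, with noon leading, on the ground that “Trapping tracks the time-integrated one-exchanged complex”.

The simulation gives 66.6 % for summer, 58.3 % for autumn, 78.0 % for noon and 66.2 % for winter, so noon leads. At 6.00 d the noon flask holds 1.19 % of complex with two exchanged beside 0.334 % of trapped intermediate, both in percent of the starting complex charged. We carry the same crossing time of 8.13 d to a summer flask dosed over 1.20 d: its stay becomes 5.40 d, which gives 60.1 %. That flask ended at 60.6 %.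

(Its constants were set for the occasion; no experiment stands behind them.)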